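## Retrosynthetic overview
1. Hernanol ⇒ cut the C3–CH2Ar bond. The enolate of (R)-β-(4-silyloxy-3-methoxybenzyl)-γ-butyrolactone is alkylated anti with 3,4,5-trimethoxybenzyl bromide, and the silyl group is removed in the same flask.
2. (R)-Lactone ⇒ cut the C4–C5 bond and the acyl–O bond in one operation. The fragments are formaldehyde and the chiral-carbene homoenolate of (E)-4-arylbut-2-enal, so the enal β-carbon and the formaldehyde carbon, both normally electrophilic, are joined.
3. Enal ⇒ cross-metathesis of O-silyl eugenol with crotonaldehyde; O-silyl eugenol ⇒ eugenol.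
4. Rings: both arenes are bought. The butyrolactone is the only ring made, and it closes in the key step. C4 is set by the catalyst and C3 is set by C4.

Assumption: the sense of induction of the (5aS,10bR) triazolium salt in step 3 comes from a face-shielding model, not from a direct precedent. Both antipodes of the salt are sold, and the one that gives the (R)-lactone (checked by chiral HPLC and by the rotation of the final product) is used.

## Route

Step 1
Reactants: 1 eugenol (4-allyl-2-methoxyphenol); 2 tert-butyldimethylsilyl chloride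
Product: 3 (4-allyl-2-methoxyphenoxy)(tert-butyl)dimethylsilane (O-TBS-eugenol)
Conditions: 2 (1.1 equiv), imidazole (1.5 equiv), DMF, 23 °C, 2 h
Reagents that add atoms: tert-butyldimethylsilyl chloride (2), CC(C)(C)[Si](C)(C)Cl
Why: Imidazole-promoted phenol silylation caps the OH, which would otherwise protonate the homoenolate or intercept the acyl azolium in step 3 (redox esterification); no stereocentre is involved.

Step 2
Reactants: 3 O-TBS-eugenol; 4 (E)-crotonaldehyde
Product: 5 (E)-4-[4-(tert-butyldimethylsilyloxy)-3-methoxyphenyl]but-2-enal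
Conditions: 4 (4 equiv), second-generation Hoveyda–Grubbs catalyst RuCl2(H2IMes)(=CH-C6H4-2-OiPr) (C31H38Cl2N2ORu, 2.5 mol%), 1,4-benzoquinone (10 mol%), CH2Cl2, 40 °C, 6 h
Reagents that add atoms: (E)-crotonaldehyde (4), C/C=C/C=O
Why: Olefin cross-metathesis of a reactive terminal allylarene with an electron-poor enal partner gives the cross product selectively as the thermodynamic E-enal while propene escapes, and benzoquinone suppresses Ru–H-mediated allyl-to-propenyl isomerisation.

Step 3 (key step)
Reactants: 5 (E)-4-[4-(tert-butyldimethylsilyloxy)-3-methoxyphenyl]but-2-enal; 6 formaldehyde (weighed in as dried paraformaldehyde)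
Product: 9 (R)-4-[4-(tert-butyldimethylsilyloxy)-3-methoxybenzyl]dihydrofuran-2(3H)-one, via extended Breslow dienol 7 (not isolated), via acyl azolium alkoxide 8 (not isolated)
Conditions: anhydrous (5aS,10bR)-2-(2,4,6-trimethylphenyl)-5a,10b-dihydro-4H,6H-indeno[2,1-b][1,2,4]triazolo[4,3-d][1,4]oxazin-2-ium chloride (C21H22ClN3O, 12 mol%), KN(SiMe3)2 (10 mol%, so no free base remains), (CH2O)n (3 equiv), THF, 40 °C, 5 added by syringe pump over 6 h
Reagents that add atoms: formaldehyde (6), C=O
Why: Proposed new method: the carbene adds to the formyl group of 5 and a proton shift gives dienol 7, whose β-carbon is now nucleophilic (homoenolate) and attacks formaldehyde, the least hindered and most electrophilic aldehyde present and kept dilute by slow release from the polymer, on the face of 7 left open by the indane wall with the enol O–H hydrogen-bonded to the incoming C=O, which sets C4 as R, after which tautomerisation to 8 and 5-exo-trig acyl transfer close the lactone and release the carbene; the closest known reaction types are the carbene-catalysed homoenolate annulation of enals with aldehydes or activated ketones to γ-butyrolactones and the carbene-catalysed hydroxymethylation of aldehydes with paraformaldehyde, in which formaldehyde acts only as the acceptor.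

Step 4
Reactants: 9 (R)-4-[4-(tert-butyldimethylsilyloxy)-3-methoxybenzyl]dihydrofuran-2(3H)-one; 10 3,4,5-trimethoxybenzyl bromide
Product: 13 (3R,4R)-4-(4-hydroxy-3-methoxybenzyl)-3-(3,4,5-trimethoxybenzyl)dihydrofuran-2(3H)-one (hernanol), via lithium enolate 11 (not isolated), via O-TBS-hernanol 12 (not isolated)
Conditions: LiN(SiMe3)2 (1.1 equiv), THF, −78 °C, 45 min; 10 (1.05 equiv), DMPU (2 equiv), −78 → −30 °C; then AcOH (4 equiv), Bu4NF (3 equiv), 0 °C, 30 min
Reagents that add atoms: 3,4,5-trimethoxybenzyl bromide (10), COc1cc(CBr)cc(OC)c1OC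
Why: In this substrate-controlled lactone enolate alkylation (SN2) the C4 benzyl group shields the syn face of planar enolate 11, so 10 enters anti and sets C3 as R (the trans and also thermodynamic isomer, typically >20:1), and acetic-acid-buffered fluoride then cleaves the aryl silyl ether without ionising the phenol or touching C3.

## Compound list
1 | eugenol (4-allyl-2-methoxyphenol) | C=CCc1ccc(O)c(OC)c1 | starting material
2 | tert-butyldimethylsilyl chloride | CC(C)(C)[Si](C)(C)Cl | starting material
3 | (4-allyl-2-methoxyphenoxy)(tert-butyl)dimethylsilane | C=CCc1ccc(O[Si](C)(C)C(C)(C)C)c(OC)c1 | intermediate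
4 | (E)-crotonaldehyde | C/C=C/C=O | starting material
5 | (E)-4-[4-(tert-butyldimethylsilyloxy)-3-methoxyphenyl]but-2-enal | O=C/C=C/Cc1ccc(O[Si](C)(C)C(C)(C)C)c(OC)c1 | intermediate
6 | formaldehyde (used as paraformaldehyde) | C=O | starting material
7 | extended Breslow dienol: adduct of the (5aS,10bR)-triazolylidene with 5, the homoenolate equivalent | OC(/C=C/Cc1ccc(O[Si](C)(C)C(C)(C)C)c(OC)c1)=C1N(c2c(C)cc(C)cc2C)N=C2CO[C@H]3Cc4ccccc4[C@H]3N12 | intermediate
8 | acyl azolium alkoxide: (R)-4-oxido-3-(arylmethyl)butanoyl triazolium zwitterion | [O-]C[C@H](Cc1ccc(O[Si](C)(C)C(C)(C)C)c(OC)c1)CC(=O)C1=[N+](c2c(C)cc(C)cc2C)N=C2CO[C@H]3Cc4ccccc4[C@H]3N12 | intermediate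
9 | (R)-4-[4-(tert-butyldimethylsilyloxy)-3-methoxybenzyl]dihydrofuran-2(3H)-one | COc1cc(C[C@H]2COC(=O)C2)ccc1O[Si](C)(C)C(C)(C)C | intermediate
10 | 3,4,5-trimethoxybenzyl bromide | COc1cc(CBr)cc(OC)c1OC | starting material
11 | lithium enolate of 9 | COc1cc(C[C@H]2COC([O-])=C2)ccc1O[Si](C)(C)C(C)(C)C.[Li+] | intermediate
12 | O-TBS-hernanol, (3R,4R)-4-[4-(tert-butyldimethylsilyloxy)-3-methoxybenzyl]-3-(3,4,5-trimethoxybenzyl)dihydrofuran-2(3H)-one | COc1cc(C[C@H]2COC(=O)[C@@H]2Cc2cc(OC)c(OC)c(OC)c2)ccc1O[Si](C)(C)C(C)(C)C | intermediate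
13 | hernanol, (3R,4R)-4-(4-hydroxy-3-methoxybenzyl)-3-(3,4,5-trimethoxybenzyl)dihydrofuran-2(3H)-one | COc1cc(C[C@H]2COC(=O)[C@@H]2Cc2cc(OC)c(OC)c(OC)c2)ccc1O | target

## Totals
Total step count: 4. Longest linear sequence: 4 (1 → 3 → 5 → 9 → 13).

## Steps most likely to fail, with fallbacks

**Step 3 (highest risk).**
- Formaldehyde may tie up the carbene and feed formoin-type self-condensation.
- Dienol 7 may react at C1 to give a hydroxymethyl ketone, or it may be protonated at the β-carbon.
- Enal 5 may dimerise or drift to the styrenyl isomer.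
- The small electrophile may give only moderate ee.

The fallback keeps the same bond and the same polarity, but the nucleophilic β-carbon is carried as a stoichiometric chiral boron homoenolate equivalent. It sets out from 3. Cross-metathesis with tert-butyl acrylate, using the same ruthenium catalyst, gives tert-butyl (E)-4-[4-(tert-butyldimethylsilyloxy)-3-methoxyphenyl]but-2-enoate F1. Copper-catalysed enantioselective conjugate borylation follows. It uses B2pin2, CuCl, NaOtBu and MeOH in THF, with the antipode of 1-[2-(diphenylphosphino)ferrocenyl]ethyldicyclohexylphosphine that gives the R product. The product is tert-butyl (R)-4-[4-(tert-butyldimethylsilyloxy)-3-methoxyphenyl]-3-(4,4,5,5-tetramethyl-1,3,2-dioxaborolan-2-yl)butanoate F2. Matteson homologation (BrCH2Cl, n-BuLi, THF, −78 → 23 °C) moves the stereodefined β-carbon from boron onto the CH2 unit with retention. This gives tert-butyl (R)-3-[4-(tert-butyldimethylsilyloxy)-3-methoxybenzyl]-4-(4,4,5,5-tetramethyl-1,3,2-dioxaborolan-2-yl)butanoate F3. Oxidation with H2O2 at pH 7 gives tert-butyl (R)-3-[4-(tert-butyldimethylsilyloxy)-3-methoxybenzyl]-4-hydroxybutanoate F4. Catalytic p-TsOH in warm toluene closes F4 to the lactone, and the fallback comes back to the route at 9.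

**Step 2.**
- The allylarene may isomerise to the propenyl (isoeugenol-type) ether.
- It may homodimerise.
- The skipped enal may suffer on silica.

The fallback replaces metathesis by cleavage and olefination, and it sets out from 3. Lemieux–Johnson cleavage (OsO4 cat., NaIO4, 2,6-lutidine, dioxane/H2O) gives 2-[4-(tert-butyldimethylsilyloxy)-3-methoxyphenyl]acetaldehyde F5. F5 is used at once in a Wittig olefination with Ph3P=CHCHO (toluene, 23–40 °C). This gives the E-enal, and the fallback comes back to the route at 5.

**Step 4.**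
- The benzylic bromide is labile.
- Alkylation may stall or run on to the dialkylated lactone.
- Left-over bromide could O-alkylate the freed phenol.

The fallback replaces alkylation by aldol addition and hydrogenolysis, and it sets out from 9. Enolate 11 is made as before and is trapped at −78 °C with 3,4,5-trimethoxybenzaldehyde, again anti to the C4 substituent. The product is (3S,4R)-4-[4-(tert-butyldimethylsilyloxy)-3-methoxybenzyl]-3-[hydroxy(3,4,5-trimethoxyphenyl)methyl]dihydrofuran-2(3H)-one F6, a mixture of carbinol epimers in which both epimers are usable. Hydrogenolysis of the electron-rich benzylic C–O bond (H2, Pd/C, AcOH, 40 °C) leaves both ring stereocentres untouched, and the fallback comes back to the route at 12. Compound 12 is then isolated and desilylated with Bu4NF/AcOH as in the second half of step 4.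

## Further compounds
F1 | step 3 | tert-butyl (E)-4-[4-(tert-butyldimethylsilyloxy)-3-methoxyphenyl]but-2-enoate | CC(C)(C)OC(=O)/C=C/Cc1ccc(O[Si](C)(C)C(C)(C)C)c(OC)c1
F2 | step 3 | tert-butyl (R)-4-[4-(tert-butyldimethylsilyloxy)-3-methoxyphenyl]-3-(4,4,5,5-tetramethyl-1,3,2-dioxaborolan-2-yl)butanoate | COc1cc(C[C@@H](B2OC(C)(C)C(C)(C)O2)CC(=O)OC(C)(C)C)ccc1O[Si](C)(C)C(C)(C)C
F3 | step 3 | tert-butyl (R)-3-[4-(tert-butyldimethylsilyloxy)-3-methoxybenzyl]-4-(4,4,5,5-tetramethyl-1,3,2-dioxaborolan-2-yl)butanoate | COc1cc(C[C@@H](CB2OC(C)(C)C(C)(C)O2)CC(=O)OC(C)(C)C)ccc1O[Si](C)(C)C(C)(C)C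
F4 | step 3 | tert-butyl (R)-3-[4-(tert-butyldimethylsilyloxy)-3-methoxybenzyl]-4-hydroxybutanoate | COc1cc(C[C@@H](CO)CC(=O)OC(C)(C)C)ccc1O[Si](C)(C)C(C)(C)C
F5 | step 2 | 2-[4-(tert-butyldimethylsilyloxy)-3-methoxyphenyl]acetaldehyde | O=CCc1ccc(O[Si](C)(C)C(C)(C)C)c(OC)c1
F6 | step 4 | (3S,4R)-4-[4-(tert-butyldimethylsilyloxy)-3-methoxybenzyl]-3-[hydroxy(3,4,5-trimethoxyphenyl)methyl]dihydrofuran-2(3H)-one (carbinol epimers) | COc1cc(C[C@H]2COC(=O)[C@@H]2C(O)c2cc(OC)c(OC)c(OC)c2)ccc1O[Si](C)(C)C(C)(C)C
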